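**Retrosynthetic overview** (rings A–F in the order of the SMILES: A = terminal 2,4,6-trihydroxyphenyl, D = pentaoxygenated ring, F = terminal 3,4,5-trihydroxyphenyl)
1. Target ⇐ global O-demethylation of the pentadeca-O-methyl ether; all six rings are bought as polymethoxyarenes, so no ring is built.
2. Every ether oxygen sits on a 2,6-dioxygenated carbon of one ring and on a less hindered carbon of the next, so each Ar–O bond is cut on the less hindered side: hindered phenol + ArF (SNAr), ArBr (Ullmann) or ArB(OH)2 (Chan–Lam).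
3. Last C–O bond is D–O–E: tetramer phenol A-B-C-D–OH + bromide Br–E–O–F (E–F made by Chan–Lam, which keeps the bromide).
4. The hindered phenols are unmasked from ArCHO by Baeyer–Villiger/Dakin oxidation; ring C enters as 4-fluoro-2,6-dimethoxybenzaldehyde, ring D as 6-bromo-2,3,4-trimethoxybenzaldehyde (Rieche formylation).
5. Order of ring joining: B–C (SNAr) → A–BC (Ullmann) → ABC–D (Ullmann); E–F (Chan–Lam); ABCD + EF (Ullmann); deprotection.

Assumption: the target has no stereocentre (it is achiral), so no enantiocontrol is needed; compounds 1, 2, 4, 8 and 14 are taken as catalogue chemicals.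

**Step 1**
Reactants: 1 4-bromo-2,6-dimethoxyphenol; 2 4-fluoro-2,6-dimethoxybenzaldehyde
Product: 3 4-(4-bromo-2,6-dimethoxyphenoxy)-2,6-dimethoxybenzaldehyde
Conditions: K2CO3, DMF, 110 °C
Reagents that add atoms: none
Why: SNAr (addition–elimination) in which the para-formyl group activates the C–F bond toward the hindered phenoxide of 1, while the unactivated C–Br bond is inert without copper; no stereocentre is formed.

**Step 2**
Reactants: 3 4-(4-bromo-2,6-dimethoxyphenoxy)-2,6-dimethoxybenzaldehyde; 4 2,4,6-trimethoxyphenol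
Product: 5 4-[2,6-dimethoxy-4-(2,4,6-trimethoxyphenoxy)phenoxy]-2,6-dimethoxybenzaldehyde
Conditions: CuI (10 mol%), picolinic acid (20 mol%), K3PO4, DMSO, 90 °C, Ar
Reagents that add atoms: none
Why: Ligand-accelerated Ullmann diaryl ether coupling accepts a 2,6-disubstituted phenol when the aryl bromide is unhindered, and the non-enolisable aldehyde survives K3PO4; no stereocentre is formed.

**Step 3**
Reactants: 5 4-[2,6-dimethoxy-4-(2,4,6-trimethoxyphenoxy)phenoxy]-2,6-dimethoxybenzaldehyde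
Product: 7 4-[2,6-dimethoxy-4-(2,4,6-trimethoxyphenoxy)phenoxy]-2,6-dimethoxyphenol, via aryl formate 6 (not isolated)
Conditions: mCPBA (1.2 equiv), CH2Cl2, 0 °C to rt; then Et3N (cat.), MeOH, rt
Reagents that add atoms: mCPBA, OOC(=O)c1cccc(Cl)c1
Why: Baeyer–Villiger (Dakin-type) oxidation in which the electron-rich aryl group migrates in the Criegee adduct to give the formate, which mild methanolysis cleaves to the new hindered phenol; no stereocentre is formed.

**Step 4**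
Reactants: 8 5-bromo-1,2,3-trimethoxybenzene
Product: 10 6-bromo-2,3,4-trimethoxybenzaldehyde, via α-chlorobenzyl methyl ether 9 (not isolated)
Conditions: Cl2CHOMe, TiCl4, CH2Cl2, −10 to 0 °C; then ice-water
Reagents that add atoms: dichloromethyl methyl ether, COC(Cl)Cl; water, O
Why: Rieche formylation; the two free positions of 8 are equivalent, so only one regioisomer can form, and the transient racemic α-chloro ether hydrolyses to the achiral aldehyde on quench.

**Step 5**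
Reactants: 7 4-[2,6-dimethoxy-4-(2,4,6-trimethoxyphenoxy)phenoxy]-2,6-dimethoxyphenol; 10 6-bromo-2,3,4-trimethoxybenzaldehyde
Product: 11 6-{4-[2,6-dimethoxy-4-(2,4,6-trimethoxyphenoxy)phenoxy]-2,6-dimethoxyphenoxy}-2,3,4-trimethoxybenzaldehyde
Conditions: CuI (20 mol%), picolinic acid (40 mol%), K3PO4, DMSO, 100 °C, Ar
Reagents that add atoms: none
Why: Ullmann diaryl ether coupling in which the ortho-formyl group accelerates copper insertion into the C–Br bond of 10 and so offsets the steric demand of the 2,6-dimethoxyphenol; no stereocentre is formed.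

**Step 6**
Reactants: 11 6-{4-[2,6-dimethoxy-4-(2,4,6-trimethoxyphenoxy)phenoxy]-2,6-dimethoxyphenoxy}-2,3,4-trimethoxybenzaldehyde
Product: 13 6-{4-[2,6-dimethoxy-4-(2,4,6-trimethoxyphenoxy)phenoxy]-2,6-dimethoxyphenoxy}-2,3,4-trimethoxyphenol, via aryl formate 12 (not isolated)
Conditions: mCPBA (1.2 equiv), CH2Cl2, 0 °C to rt; then Et3N (cat.), MeOH, rt
Reagents that add atoms: mCPBA, OOC(=O)c1cccc(Cl)c1
Why: Baeyer–Villiger (Dakin-type) oxidation; the aryl group bearing ortho- and para-oxygen donors migrates, and methanolysis of the formate frees the phenol that becomes the D–O–E oxygen; no stereocentre is formed.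

**Step 7**
Reactants: 1 4-bromo-2,6-dimethoxyphenol; 14 (3,4,5-trimethoxyphenyl)boronic acid (2.5 equiv)
Product: 15 5-(4-bromo-2,6-dimethoxyphenoxy)-1,2,3-trimethoxybenzene
Conditions: Cu(OAc)2, pyridine, 4 Å MS, CH2Cl2, air, rt
Reagents that add atoms: none
Why: Chan–Lam (Chan–Evans–Lam) oxidative O-arylation runs at room temperature under air, accepts a 2,6-disubstituted phenol with an unhindered boronic acid and leaves the aryl bromide untouched for step 8; no stereocentre is formed.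

**Step 8**
Reactants: 13 6-{4-[2,6-dimethoxy-4-(2,4,6-trimethoxyphenoxy)phenoxy]-2,6-dimethoxyphenoxy}-2,3,4-trimethoxyphenol; 15 5-(4-bromo-2,6-dimethoxyphenoxy)-1,2,3-trimethoxybenzene (1.5 equiv)
Product: 16 5-[4-(6-{4-[2,6-dimethoxy-4-(2,4,6-trimethoxyphenoxy)phenoxy]-2,6-dimethoxyphenoxy}-2,3,4-trimethoxyphenoxy)-2,6-dimethoxyphenoxy]-1,2,3-trimethoxybenzene
Conditions: CuI (20 mol%), picolinic acid (40 mol%), K3PO4, DMSO, 110 °C, Ar
Reagents that add atoms: none
Why: Ullmann diaryl ether coupling of a hindered phenol with an unhindered aryl bromide; neither partner carries a second reactive group, so only the D–O–E bond can form; no stereocentre is formed.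

**Step 9**
Reactants: 16 pentadeca-O-methyl ether (name as in step 8)
Product: 18 5-[4-(6-{4-[2,6-dihydroxy-4-(2,4,6-trihydroxyphenoxy)phenoxy]-2,6-dihydroxyphenoxy}-2,3,4-trihydroxyphenoxy)-2,6-dihydroxyphenoxy]benzene-1,2,3-triol (CNP0175585.0), via per-O-dibromoboryl ether 17 (not isolated)
Conditions: BBr3 (30 equiv), CH2Cl2, −78 °C to rt, Ar; then H2O, 0 °C
Reagents that add atoms: none
Why: Lewis-acid ether cleavage in which bromide attacks the methyl carbon of each O–B complex (SN2), so the sp2 diaryl ether bonds stay intact and the borate esters hydrolyse on quench; the product is achiral.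

**Compound list**
1 | 4-bromo-2,6-dimethoxyphenol | COc1cc(Br)cc(OC)c1O | starting material
2 | 4-fluoro-2,6-dimethoxybenzaldehyde | COc1cc(F)cc(OC)c1C=O | starting material
3 | 4-(4-bromo-2,6-dimethoxyphenoxy)-2,6-dimethoxybenzaldehyde | COc1cc(Br)cc(OC)c1Oc1cc(OC)c(C=O)c(OC)c1 | intermediate
4 | 2,4,6-trimethoxyphenol | COc1cc(OC)c(O)c(OC)c1 | starting material
5 | 4-[2,6-dimethoxy-4-(2,4,6-trimethoxyphenoxy)phenoxy]-2,6-dimethoxybenzaldehyde | COc1cc(OC)c(Oc2cc(OC)c(Oc3cc(OC)c(C=O)c(OC)c3)c(OC)c2)c(OC)c1 | intermediate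
6 | 4-[2,6-dimethoxy-4-(2,4,6-trimethoxyphenoxy)phenoxy]-2,6-dimethoxyphenyl formate (formed in the flask) | COc1cc(OC)c(Oc2cc(OC)c(Oc3cc(OC)c(OC=O)c(OC)c3)c(OC)c2)c(OC)c1 | intermediate
7 | 4-[2,6-dimethoxy-4-(2,4,6-trimethoxyphenoxy)phenoxy]-2,6-dimethoxyphenol | COc1cc(OC)c(Oc2cc(OC)c(Oc3cc(OC)c(O)c(OC)c3)c(OC)c2)c(OC)c1 | intermediate
8 | 5-bromo-1,2,3-trimethoxybenzene | COc1cc(Br)cc(OC)c1OC | starting material
9 | 1-bromo-2-[chloro(methoxy)methyl]-3,4,5-trimethoxybenzene (racemic, formed in the flask) | COC(Cl)c1c(Br)cc(OC)c(OC)c1OC | intermediate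
10 | 6-bromo-2,3,4-trimethoxybenzaldehyde | O=Cc1c(Br)cc(OC)c(OC)c1OC | intermediate
11 | 6-{4-[2,6-dimethoxy-4-(2,4,6-trimethoxyphenoxy)phenoxy]-2,6-dimethoxyphenoxy}-2,3,4-trimethoxybenzaldehyde | COc1cc(OC)c(Oc2cc(OC)c(Oc3cc(OC)c(Oc4cc(OC)c(OC)c(OC)c4C=O)c(OC)c3)c(OC)c2)c(OC)c1 | intermediate
12 | 6-{4-[2,6-dimethoxy-4-(2,4,6-trimethoxyphenoxy)phenoxy]-2,6-dimethoxyphenoxy}-2,3,4-trimethoxyphenyl formate (formed in the flask) | COc1cc(OC)c(Oc2cc(OC)c(Oc3cc(OC)c(Oc4cc(OC)c(OC)c(OC)c4OC=O)c(OC)c3)c(OC)c2)c(OC)c1 | intermediate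
13 | 6-{4-[2,6-dimethoxy-4-(2,4,6-trimethoxyphenoxy)phenoxy]-2,6-dimethoxyphenoxy}-2,3,4-trimethoxyphenol | COc1cc(OC)c(Oc2cc(OC)c(Oc3cc(OC)c(Oc4cc(OC)c(OC)c(OC)c4O)c(OC)c3)c(OC)c2)c(OC)c1 | intermediate
14 | (3,4,5-trimethoxyphenyl)boronic acid | COc1cc(B(O)O)cc(OC)c1OC | starting material
15 | 5-(4-bromo-2,6-dimethoxyphenoxy)-1,2,3-trimethoxybenzene | COc1cc(Br)cc(OC)c1Oc1cc(OC)c(OC)c(OC)c1 | intermediate
16 | 5-[4-(6-{4-[2,6-dimethoxy-4-(2,4,6-trimethoxyphenoxy)phenoxy]-2,6-dimethoxyphenoxy}-2,3,4-trimethoxyphenoxy)-2,6-dimethoxyphenoxy]-1,2,3-trimethoxybenzene | COc1cc(OC)c(Oc2cc(OC)c(Oc3cc(OC)c(Oc4cc(OC)c(OC)c(OC)c4Oc4cc(OC)c(Oc5cc(OC)c(OC)c(OC)c5)c(OC)c4)c(OC)c3)c(OC)c2)c(OC)c1 | intermediate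
17 | pentadecakis(O-dibromoboryl) derivative of 18 (formed in the flask) | BrB(Br)Oc1cc(OB(Br)Br)c(Oc2cc(OB(Br)Br)c(Oc3cc(OB(Br)Br)c(Oc4cc(OB(Br)Br)c(OB(Br)Br)c(OB(Br)Br)c4Oc4cc(OB(Br)Br)c(Oc5cc(OB(Br)Br)c(OB(Br)Br)c(OB(Br)Br)c5)c(OB(Br)Br)c4)c(OB(Br)Br)c3)c(OB(Br)Br)c2)c(OB(Br)Br)c1 | intermediate
18 | 5-[4-(6-{4-[2,6-dihydroxy-4-(2,4,6-trihydroxyphenoxy)phenoxy]-2,6-dihydroxyphenoxy}-2,3,4-trihydroxyphenoxy)-2,6-dihydroxyphenoxy]benzene-1,2,3-triol (CNP0175585.0, achiral) | Oc1cc(O)c(Oc2cc(O)c(Oc3cc(O)c(Oc4cc(O)c(O)c(O)c4Oc4cc(O)c(Oc5cc(O)c(O)c(O)c5)c(O)c4)c(O)c3)c(O)c2)c(O)c1 | target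

**Step count and risks**
Total step count: 9. Longest linear sequence: 7 (steps 1, 2, 3, 5, 6, 8, 9); steps 4 and 7 are side branches of one step each.

Most likely to fail, first: step 5. A doubly ortho-substituted trimeric phenol must attack a bromide that is itself ortho-substituted, so conversion may be low and hydrodebromination of 10 may compete. Fallback: form the crowded C–O–D bond first on monomers. It sets out from 1 and 10 (with 2 and 4 for the partner) and comes back at 11, replacing steps 1, 2, 3 and 5 with the same number of operations. Phenol 1 is coupled under the same copper catalysis with excess 10, whose C–Br bond is ortho-formyl-activated whereas the C–Br bond of the phenoxide of 1 is deactivated, to give 6-(4-bromo-2,6-dimethoxyphenoxy)-2,3,4-trimethoxybenzaldehyde F1. In parallel, SNAr of 4 on 2 (K2CO3, DMF) gives 2,6-dimethoxy-4-(2,4,6-trimethoxyphenoxy)benzaldehyde F2. Baeyer–Villiger oxidation of F2 gives 2,6-dimethoxy-4-(2,4,6-trimethoxyphenoxy)phenyl formate F3, which is not isolated, and methanolysis gives 2,6-dimethoxy-4-(2,4,6-trimethoxyphenoxy)phenol F4. Ullmann coupling of F4 with the unhindered bromide of F1 then gives 11.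

Second: step 8. Phenol 13 is flanked by a methoxy and a bulky aryloxy group and bromide 15 is electron-rich, so the copper coupling may stall. Fallback: replace the copper step by a metal-free SNAr and a room-temperature Chan–Lam step. It sets out from 13 and comes back at 16, and is one step longer. SNAr of 13 on the unhindered, formyl-activated fluoride 2 gives 4-(6-{4-[2,6-dimethoxy-4-(2,4,6-trimethoxyphenoxy)phenoxy]-2,6-dimethoxyphenoxy}-2,3,4-trimethoxyphenoxy)-2,6-dimethoxybenzaldehyde F5. Baeyer–Villiger oxidation gives the corresponding 2,6-dimethoxyphenyl formate F6, which is not isolated, and methanolysis gives 4-(6-{4-[2,6-dimethoxy-4-(2,4,6-trimethoxyphenoxy)phenoxy]-2,6-dimethoxyphenoxy}-2,3,4-trimethoxyphenoxy)-2,6-dimethoxyphenol F7. Chan–Lam arylation of F7 with boronic acid 14 then gives 16.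

Third: step 9. Fifteen ether cleavages in one operation may leave partly methylated congeners, and the free polyphenol is very polar and air-sensitive, so direct isolation may fail. Fallback: isolate through the peracetate. It sets out from 16 and comes back at 18. Compound 16 is demethylated with BBr3 as before (via 17), and the crude phenol is not purified but acetylated at once (Ac2O, pyridine, DMAP) to the pentadecaacetate of 18 F8. F8 is purified on silica, where partly methylated material is separated and resubmitted, and is then cleaved by degassed acidic methanolysis (HCl in MeOH, rt) to pure 18.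

**Further compounds**
F1 | step 5 | 6-(4-bromo-2,6-dimethoxyphenoxy)-2,3,4-trimethoxybenzaldehyde | COc1cc(Br)cc(OC)c1Oc1cc(OC)c(OC)c(OC)c1C=O
F2 | step 5 | 2,6-dimethoxy-4-(2,4,6-trimethoxyphenoxy)benzaldehyde | COc1cc(OC)c(Oc2cc(OC)c(C=O)c(OC)c2)c(OC)c1
F3 | step 5 | 2,6-dimethoxy-4-(2,4,6-trimethoxyphenoxy)phenyl formate | COc1cc(OC)c(Oc2cc(OC)c(OC=O)c(OC)c2)c(OC)c1
F4 | step 5 | 2,6-dimethoxy-4-(2,4,6-trimethoxyphenoxy)phenol | COc1cc(OC)c(Oc2cc(OC)c(O)c(OC)c2)c(OC)c1
F5 | step 8 | 4-(6-{4-[2,6-dimethoxy-4-(2,4,6-trimethoxyphenoxy)phenoxy]-2,6-dimethoxyphenoxy}-2,3,4-trimethoxyphenoxy)-2,6-dimethoxybenzaldehyde | COc1cc(OC)c(Oc2cc(OC)c(Oc3cc(OC)c(Oc4cc(OC)c(OC)c(OC)c4Oc4cc(OC)c(C=O)c(OC)c4)c(OC)c3)c(OC)c2)c(OC)c1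
F6 | step 8 | 4-(6-{4-[2,6-dimethoxy-4-(2,4,6-trimethoxyphenoxy)phenoxy]-2,6-dimethoxyphenoxy}-2,3,4-trimethoxyphenoxy)-2,6-dimethoxyphenyl formate | COc1cc(OC)c(Oc2cc(OC)c(Oc3cc(OC)c(Oc4cc(OC)c(OC)c(OC)c4Oc4cc(OC)c(OC=O)c(OC)c4)c(OC)c3)c(OC)c2)c(OC)c1
F7 | step 8 | 4-(6-{4-[2,6-dimethoxy-4-(2,4,6-trimethoxyphenoxy)phenoxy]-2,6-dimethoxyphenoxy}-2,3,4-trimethoxyphenoxy)-2,6-dimethoxyphenol | COc1cc(OC)c(Oc2cc(OC)c(Oc3cc(OC)c(Oc4cc(OC)c(OC)c(OC)c4Oc4cc(OC)c(O)c(OC)c4)c(OC)c3)c(OC)c2)c(OC)c1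
F8 | step 9 | pentadeca-O-acetyl derivative of 18 | CC(=O)Oc1cc(OC(C)=O)c(Oc2cc(OC(C)=O)c(Oc3cc(OC(C)=O)c(Oc4cc(OC(C)=O)c(OC(C)=O)c(OC(C)=O)c4Oc4cc(OC(C)=O)c(Oc5cc(OC(C)=O)c(OC(C)=O)c(OC(C)=O)c5)c(OC(C)=O)c4)c(OC(C)=O)c3)c(OC(C)=O)c2)c(OC(C)=O)c1
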